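## Structural features

The target is an isoflavone: a benzene ring (ring A) fused through C4a–C8a to a 4-pyranone (ring C) that carries a 4-hydroxyphenyl group (ring B) on C3 and a hydrogen on C2. Ring A has no hydrogen left: C5 bears OMe, C6 a (2S)-2-hydroxy-3-methylbutyl chain, C7 a free OH and C8 a prenyl group. Three oxygens in three different states (methyl ether on C5, free phenol on C7, ring oxygen O1 on C8a) therefore alternate with three carbon substituents (the C4 acyl carbon on C4a and the two chains). The only stereocentre is the carbinol carbon of the C6 chain; it has no stereogenic neighbour and is not enolisable, so it can come from the chiral pool and only has to be spared inversion. The fragile parts are the prenyl alkene, which lies ortho to the free 7-OH and closes to a dimethylchroman under strong acid (and rules out hydrogenolysis), and the C2–H end of the pyranone, which is open to hydroxide and other hard nucleophiles. The real difficulty is regiochemical: a hexasubstituted ring A with two different carbon branches and three differently treated oxygens, and no free position to direct a substitution. The plan uses the fact that ring A is a phloroglucinol nucleus (oxygens on C5, C7, C8a; carbon on C4a, C6, C8), i.e. a folded chain C4–C4a–C8a–C8–C7–C6–C5 in which the hydroxyl of the C6 branch lies gamma to C5. C5 and that oxygen can be stored as a gamma-lactone whose alkoxide is the leaving group of a ring-closing Claisen reaction, while C8a, C4 and O1 are stored as a 4-pyranone.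

## Logic of the disconnections

21 ⇒ 20. The two acetal O–CH2 bonds on O7 and O4' are cut (the two phenols are masked). One protecting group on both oxygens allows a single release. The forward step must use acid mild enough for the prenyl group next to the freed 7-OH.

20 ⇒ 19. The O5–CH3 bond is cut. In 19 the 5-OH is the only free phenol, so the methyl ether needs no selectivity among phenols. The forward step must alkylate a hydrogen-bonded, flanked hydroxyl without touching the aliphatic alcohol.

19 ⇒ 18. The O7–CH2 bond is cut. This is the point where O7 and O5 are told apart; it relies on the higher acidity of the 7-OH and the chelation of the 5-OH.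

18 ⇒ 17 (key). The C4a–C5 bond is cut and the side-chain oxygen is rejoined to C5 as a lactone. Ring A disappears: 17 is an isomer of 18 in which the hexasubstituted benzene has become a chain on a disubstituted pyranone. The positions of prenyl (C8) and hydroxyalkyl (C6) are fixed by the order of carbons in the chain. The forward step needs C4a to act as a carbon nucleophile towards the lactone carbonyl and must leave the carbinol C–O bond untouched.

17 ⇒ 8 + 15. The C6–C7 bond is cut, with an extra carboxyl on C6 in the lactone half. A lithium lactone enolate cannot be used on an ester of 8, because the C8–H of such an ester is far more acidic and would be removed first. The carboxyl on C6 in 15 allows C-acylation through a magnesium enolate under nearly neutral conditions and then leaves as CO2. The result is a convergent union of a racemic pyranone acid and a chiral lactone acid. The forward step needs acyl transfer to outrun proton transfer.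

8 ⇒ 7 ⇒ 5 + 6. The C7–C8 bond (a one-carbon electrophile at the acid oxidation level) and the C8–CH2 bond to the prenyl unit are cut. Both sit on the lateral carbon of the pyranone, the vinylogous alpha-position, so the same deprotonation serves twice. The forward steps need reaction at the exocyclic carbon and monoalkylation.

5 ⇒ 3 (through 4). The O1–C2 bond and the C4a–C8a bond are cut. The pyranone becomes an enaminone methyl ketone plus an acetyl donor. The forward step needs C-acylation of the only enolisable position and an acid closure that spares the aryl acetal.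

3 ⇒ 2 ⇒ 1. The C2–C3 bond (aminomethylene carbon) and the O4'–CH2 bond are cut. The benzylic CH2 of 2 is the only doubly activated position, so the one-carbon unit enters there and blocks it.

15 ⇒ 12 + 13 (through 14). The C6–CH2 bond of the side chain and the acyl C–O bond of the lactone are cut. The epoxide delivers the carbinol stereocentre with its C–O bond intact; the malonate delivers C6, C5 and the auxiliary carboxyl. The forward step needs attack at the terminal epoxide carbon only.

12 ⇒ 11 ⇒ 10 ⇒ 9. The epoxide C–O bond (formed with inversion at the stereocentre), the alcohol oxidation level and the C–Cl bond (formed from C–N with retention) are taken back in turn. One net inversion converts the natural amino acid 9 into the configuration required in 21.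

## Other disconnections considered

Alternative 1: The cut is at both bonds of the C4 carbonyl, C4a–C4 and C4–C3. Ring A arrives as the hexasubstituted aryl iodide A1 (iodine on C4a), C3 with ring B and C2 as the alkenyl boronate A2, and C4 as carbon monoxide. In the forward sense Pd(PPh3)4, a zerovalent palladium complex, would insert into the C4a–I bond, take up CO and couple with A2 to give the aryl 2-ethoxy-1-arylvinyl ketone A3, ring C still open. Acid would then free O8a and close O1–C2 by addition–elimination.
- In its favour: carbonylative Suzuki–Miyaura coupling is an established reaction class, whereas the ring closure of the chosen plan is untested; on precedent this alternative is the better one.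
- Also in its favour: the methyl ether on O5 is already in A1, so ring C can only close on O8a and no late differentiation of phenols is needed. The endgame of one or two deprotections is shorter than the three operations after step 11.
- Against it: the whole regiochemical problem is moved into A1, a benzene with six different substituents that would have to be made by stepwise metalation, alkylation and halogenation of a differentiated phloroglucinol ether. That is likely to take more steps than the five plus four that lead to 17.
- Also against it: the C4a–I bond is flanked by two ortho oxygens, so oxidative addition, CO insertion and transmetalation should all be slow, and CO-free coupling and protodeboronation of the electron-rich A2 would compete.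
- Comparison: both plans take the stereocentre from 12 and are equal there. The chosen plan builds ring A and its substitution pattern in one isomerisation from an acyclic chain; the alternative is safer mechanistically but is expected to be longer overall.

Alternative 2: The cut is at C7–C8 and C4a–C8a. The cyclobutenone A4 supplies C4a, C5 (with OMe), C6 (with the protected chain) and C7; the siloxyalkyne A5 supplies C8 (with prenyl) and C8a (with oxygen). On heating in toluene the two should combine by way of ketene intermediates (ring opening, [2+2] addition, ring opening, six-electron electrocyclisation) to the phenol A6.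
- In its favour: regiochemistry is set by the polarisation of the alkyne and not by aromatic substitution; in this it is the equal of the chosen plan.
- Also in its favour: the three oxygens emerge already differentiated (OMe on C5, free OH on C7, silyl ether on C8a). That is better than the chosen plan, which needs steps 12 and 13 to tell O7 from O5.
- Also in its favour: the pericyclic cascade is a known type, which is an advantage in precedent.
- Against it: A6 is only ring A. C4a still carries hydrogen, so the arylacetyl unit would have to be introduced at the last free position of a pentasubstituted, acid-sensitive arene. Friedel–Crafts conditions threaten the prenyl group and the silyl ethers, and a Fries-type detour costs steps.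
- Also against it: ring C must then be built by a formylative cyclisation, which means more operations after the key step than the three of the chosen plan. A4 and the hydrolytically labile A5 also need syntheses of their own.
- Comparison: the chosen plan closes ring A with rings B and C in place; the alternative has the better-understood key step but the poorer step economy.

Alternative 3: The cut is at C8a–O1, C4a–C4 and O1–C2, so ring C is annulated onto a finished ring A. Ring A is the silyl triflate A7 (aryne across C4a–C8a); the other partner is the cesium acrylate A8. CsF should release the aryne; the carboxylate oxygen adds to C8a, the aryl anion at C4a takes the acyl group, and the phenoxide displaces methoxide at C2 to give A9, the fully protected target.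
- In its favour: it is the most convergent of the four plans. A9 is one or two deprotections from 21, which is better economy after the key step than the chosen plan, and the methyl ether on O5 is built in.
- Also in its favour: the inductive effect of the OMe on C5 should steer the oxygen nucleophile to the distal aryne carbon C8a, the required sense, so regiocontrol by the substrate is comparable to that of the chosen plan.
- Against it: A7 needs the complete hexasubstituted ring A plus an ortho silyl triflate, the longest precursor of all.
- Also against it: the aryne is generated next to a prenyl group, and ene reactions of arynes with trisubstituted alkenes are fast. C8a is also shielded by that group.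
- Also against it: the insertion–annulation with a beta-alkoxyacrylate salt is itself an extension of known aryne acyl-transfer chemistry, so it has no clear advantage in precedent over step 11.
- Comparison: the alternative has the better endgame and comparable regiocontrol, but it is worse on precursor length and on compatibility of the reactive intermediate with the prenyl group.

Key step: step 11

Remark: atoms of all intermediates carry the numbers of the final chromone (O1, C2, C3, C4, C4a, C5–C8, C8a; O4' on ring B). Assumption: 8, 14, 15 and 17 are used as mixtures of epimers at C8 and C6, because both carbons become sp2 in step 11; only the carbinol centre derived from 9 is controlled.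

## Route

Step 1
Reactants: 1 1-(4-hydroxyphenyl)propan-2-one (4-hydroxyphenylacetone)
Product: 2 1-[4-(methoxymethoxy)phenyl]propan-2-one
Conditions: MOMCl, i-Pr2NEt, CH2Cl2, 0 → 25 °C
Reagents that add atoms: chloromethyl methyl ether, COCCl
Why: Williamson-type O-alkylation of the phenoxide by the reactive chloromethyl ether; the ketone is inert and the acetal withstands every basic step that follows.

Step 2
Reactants: 2 1-[4-(methoxymethoxy)phenyl]propan-2-one
Product: 3 4-(dimethylamino)-3-[4-(methoxymethoxy)phenyl]but-3-en-2-one
Conditions: Me2NCH(OMe)2, PhMe, 90 °C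
Reagents that add atoms: N,N-dimethylformamide dimethyl acetal, COC(OC)N(C)C
Why: Condensation of the formamide acetal at the benzylic CH2, the only position activated by both the aryl group and the ketone, gives the vinylogous amide (enaminone formation); this blocks the benzylic carbon and installs the future C2.

Step 3
Reactants: 3 4-(dimethylamino)-3-[4-(methoxymethoxy)phenyl]but-3-en-2-one
Product: 5 5-[4-(methoxymethoxy)phenyl]-2-methyl-4H-pyran-4-one, via acetylated enaminone 4 (not isolated)
Conditions: LiN(SiMe3)2 (2.2 equiv), THF, −78 °C; AcCl, −78 → 0 °C; then AcOH, 50 °C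
Reagents that add atoms: acetyl chloride, CC(=O)Cl
Why: The methyl group is now the only enolisable position, so its lithium enolate is C-acylated to the 1,3-diketone 4 (Claisen-type acylation; the second equivalent of base takes up the acidic diketone), and mild acid closes the 4-pyranone by 6-endo-trig addition of the enol oxygen to the aminomethylene carbon with loss of dimethylamine; acetic acid is weak enough to spare the aryl acetal.

Step 4
Reactants: 5 5-[4-(methoxymethoxy)phenyl]-2-methyl-4H-pyran-4-one; 6 1-bromo-3-methylbut-2-ene (prenyl bromide)
Product: 7 5-[4-(methoxymethoxy)phenyl]-2-(4-methylpent-3-en-1-yl)-4H-pyran-4-one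
Conditions: LiN(SiMe3)2 (1.05 equiv), THF, −78 °C; 6, −78 → −30 °C
Reagents that add atoms: none
Why: The base removes a proton from the 2-methyl group (vinylogous to the ring carbonyl) and the dienolate is alkylated at its exocyclic gamma-carbon by the allylic bromide (SN2), the usual site of reaction of 2-methyl-4-pyranone anions with alkyl halides; low temperature and a small excess of 5 limit a second alkylation.

Step 5
Reactants: 7 5-[4-(methoxymethoxy)phenyl]-2-(4-methylpent-3-en-1-yl)-4H-pyran-4-one
Product: 8 (2RS)-2-{5-[4-(methoxymethoxy)phenyl]-4-oxo-4H-pyran-2-yl}-5-methylhex-4-enoic acid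
Conditions: LiN(SiMe3)2 (1.2 equiv), THF, −78 °C; CO2 (excess), −78 → −20 °C; then 1 M HCl to pH 3, 0 °C
Reagents that add atoms: carbon dioxide, O=C=O
Why: A second lateral deprotonation gives the secondary dienolate, which is carboxylated at the same exocyclic carbon; cold, brief acidification frees the vinylogous beta-keto acid, which is used at once to avoid decarboxylation.

Step 6
Reactants: 9 L-valine, (2S)-2-amino-3-methylbutanoic acid
Product: 10 (2S)-2-chloro-3-methylbutanoic acid
Conditions: NaNO2, 5 M HCl, 0 → 25 °C
Reagents that add atoms: hydrogen chloride, Cl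
Why: Diazotisation in hydrochloric acid replaces NH2 by Cl with net retention (double inversion through the alpha-lactone formed by carboxylate participation), so the (S) configuration is kept.

Step 7
Reactants: 10 (2S)-2-chloro-3-methylbutanoic acid
Product: 11 (2S)-2-chloro-3-methylbutan-1-ol
Conditions: LiAlH4, Et2O, 0 °C
Reagents that add atoms: none
Why: LiAlH4 reduces the carboxylic acid to the primary alcohol at 0 °C without displacing the secondary chloride; the stereocentre is not involved.

Step 8
Reactants: 11 (2S)-2-chloro-3-methylbutan-1-ol
Product: 12 (2R)-2-(propan-2-yl)oxirane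
Conditions: KOH (50% aq), 0 → 60 °C, product distilled out
Reagents that add atoms: none
Why: Intramolecular Williamson closure: the primary alkoxide displaces chloride from the rear, so the stereocentre is inverted once and the (R)-epoxide results, the configuration that maps onto the (S)-carbinol of the target.

Step 9
Reactants: 12 (2R)-2-(propan-2-yl)oxirane; 13 dimethyl malonate
Product: 15 (5S)-2-oxo-5-(propan-2-yl)oxolane-3-carboxylic acid, via lactone methyl ester 14 (not isolated)
Conditions: NaOMe, MeOH, 60 °C (sealed); then 2 M NaOH, 25 °C; then HCl to pH 1, 0 °C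
Reagents that add atoms: sodium hydroxide, [Na+].[OH-]
Why: The malonate anion opens the epoxide at the unhindered CH2 (SN2; the C–O bond of the stereocentre is untouched) and the alkoxide lactonises onto one ester to give 14; saponification and re-acidification, on which the gamma-hydroxy diacid relactonises, leave the malonic half-ester 15, whose C3 epimers are of no consequence.

Step 10
Reactants: 8 (2RS)-2-{5-[4-(methoxymethoxy)phenyl]-4-oxo-4H-pyran-2-yl}-5-methylhex-4-enoic acid; 15 (5S)-2-oxo-5-(propan-2-yl)oxolane-3-carboxylic acid
Product: 17 (5S)-3-(2-{5-[4-(methoxymethoxy)phenyl]-4-oxo-4H-pyran-2-yl}-5-methylhex-4-enoyl)-5-(propan-2-yl)oxolan-2-one, via acyl imidazolide 16 (not isolated)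
Conditions: 8, 1,1'-carbonyldiimidazole, THF, 25 °C; added to 15 + i-PrMgCl (2 equiv per 15), THF, 0 °C; 25 → 40 °C; then 1 M HCl, 0 °C
Reagents that add atoms: none
Why: Decarboxylative Claisen condensation: the magnesium enolate–carboxylate of the malonic half-ester 15 is C-acylated by the acyl imidazolide 16 under nearly neutral conditions and loses CO2, which gives the beta-keto lactone without exposing 16 (acidic at C8) to a strongly basic enolate; should 16 shed imidazole to a ketene, capture by the same magnesium enolate at carbon leads to the same product.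

Step 11
Reactants: 17 (5S)-3-(2-{5-[4-(methoxymethoxy)phenyl]-4-oxo-4H-pyran-2-yl}-5-methylhex-4-enoyl)-5-(propan-2-yl)oxolan-2-one
Product: 18 5,7-dihydroxy-6-[(2S)-2-hydroxy-3-methylbutyl]-3-[4-(methoxymethoxy)phenyl]-8-(3-methylbut-2-en-1-yl)-4H-chromen-4-one
Conditions: LiN(SiMe3)2 (2.5 equiv), THF, −78 → 25 °C; then 1 M HCl, 0 °C
Reagents that add atoms: none
Why: Proposed new method: the base should remove the C6–H of the beta-keto lactone and the C8–H, giving a dianion in which the C8 charge is delocalised through C8a=C4a into the pyranone carbonyl, so that the pyranone CH (C4a) becomes the alpha-carbon of a dienolate and adds to the lactone carbonyl C5. The tetrahedral intermediate expels the gamma-alkoxide, which stays as the side-chain hydroxyl with its C–O bond intact, and loss of the doubly activated C4a–H gives the aromatic phenoxide, which makes the sequence irreversible. The closest known reaction type is the base-mediated Claisen cyclisation of open-chain 3,5,7-tricarbonyl esters to acylphloroglucinols; here the C8a and C4 carbonyls of that chain are stored as a 4-pyranone, a known mask for a 1,3,5-triketone, and what is untested is a pyranone dienolate acylated at its ring carbon by an ester. Ring A closes in a 6-exo-trig mode at the lactone carbonyl; classified by the reacting O–C4=C4a enolate unit it is 6-(enolexo)-exo-trig, not enolendo, with the C8a=C8 bond of the dienolate inside the new ring, a favoured closure. No stereocentre is formed: the two epimeric centres of 17 become sp2, and the carbinol centre, which is not enolisable and whose C–O bond is not broken, is carried through unchanged. The step needs carbon and not oxygen acylation, attack on the lactone and not on a ketone, and prenyl on C8 with the hydroxyalkyl chain on C6. O-acylation or attack by C8 would require a four-membered or bridged ring; the only other six-membered closure, aldol attack of C6 on C4, would give a bridged bicycle at a poorly electrophilic vinylogous ester; and the substituent positions are fixed by the order of carbons along the chain.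

Step 12
Reactants: 18 5,7-dihydroxy-6-[(2S)-2-hydroxy-3-methylbutyl]-3-[4-(methoxymethoxy)phenyl]-8-(3-methylbut-2-en-1-yl)-4H-chromen-4-one
Product: 19 5-hydroxy-6-[(2S)-2-hydroxy-3-methylbutyl]-7-(methoxymethoxy)-3-[4-(methoxymethoxy)phenyl]-8-(3-methylbut-2-en-1-yl)-4H-chromen-4-one
Conditions: MOMCl (1.1 equiv), K2CO3, acetone, 0 → 25 °C
Reagents that add atoms: chloromethyl methyl ether, COCCl
Why: The 7-OH is the most acidic phenol (conjugated with the C4 carbonyl) and is etherified first (Williamson reaction); the 5-OH is held in a hydrogen bond to C4=O and the aliphatic alcohol is not ionised by K2CO3, so one equivalent of the chloromethyl ether should be selective.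

Step 13
Reactants: 19 5-hydroxy-6-[(2S)-2-hydroxy-3-methylbutyl]-7-(methoxymethoxy)-3-[4-(methoxymethoxy)phenyl]-8-(3-methylbut-2-en-1-yl)-4H-chromen-4-one
Product: 20 6-[(2S)-2-hydroxy-3-methylbutyl]-5-methoxy-7-(methoxymethoxy)-3-[4-(methoxymethoxy)phenyl]-8-(3-methylbut-2-en-1-yl)-4H-chromen-4-one
Conditions: MeI (excess), K2CO3, DMF, 40 °C
Reagents that add atoms: iodomethane, CI
Why: With O7 and O4' blocked the chelated 5-OH is the only acidic site and is methylated under more forcing Williamson conditions; K2CO3 does not ionise the secondary alcohol.

Step 14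
Reactants: 20 6-[(2S)-2-hydroxy-3-methylbutyl]-5-methoxy-7-(methoxymethoxy)-3-[4-(methoxymethoxy)phenyl]-8-(3-methylbut-2-en-1-yl)-4H-chromen-4-one
Product: 21 7-hydroxy-6-[(2S)-2-hydroxy-3-methylbutyl]-3-(4-hydroxyphenyl)-5-methoxy-8-(3-methylbut-2-en-1-yl)-4H-chromen-4-one (CNP0323282.1)
Conditions: 3 M HCl (aq), MeOH, 40 °C
Reagents that add atoms: none
Why: Acid-catalysed methanolysis cleaves both aryl methoxymethyl acetals in one operation; dilute acid at moderate temperature is chosen because the freed 7-OH lies next to the prenyl group, and the methyl ether and the secondary alcohol are stable to it.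

## Compound list

1 | 1-(4-hydroxyphenyl)propan-2-one | CC(=O)Cc1ccc(O)cc1 | starting material
2 | 1-[4-(methoxymethoxy)phenyl]propan-2-one | CC(=O)Cc1ccc(OCOC)cc1 | intermediate
3 | 4-(dimethylamino)-3-[4-(methoxymethoxy)phenyl]but-3-en-2-one | CC(=O)C(=CN(C)C)c1ccc(OCOC)cc1 | intermediate
4 | 1-(dimethylamino)-2-[4-(methoxymethoxy)phenyl]hex-1-ene-3,5-dione | CN(C)C=C(c1ccc(OCOC)cc1)C(=O)CC(C)=O | intermediate (not isolated)
5 | 5-[4-(methoxymethoxy)phenyl]-2-methyl-4H-pyran-4-one | CC1=CC(=O)C(=CO1)c1ccc(OCOC)cc1 | intermediate
6 | 1-bromo-3-methylbut-2-ene | CC(C)=CCBr | starting material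
7 | 5-[4-(methoxymethoxy)phenyl]-2-(4-methylpent-3-en-1-yl)-4H-pyran-4-one | CC(C)=CCCC1=CC(=O)C(=CO1)c1ccc(OCOC)cc1 | intermediate
8 | (2RS)-2-{5-[4-(methoxymethoxy)phenyl]-4-oxo-4H-pyran-2-yl}-5-methylhex-4-enoic acid | CC(C)=CCC(C(=O)O)C1=CC(=O)C(=CO1)c1ccc(OCOC)cc1 | intermediate
9 | L-valine, (2S)-2-amino-3-methylbutanoic acid | CC(C)[C@H](N)C(=O)O | starting material
10 | (2S)-2-chloro-3-methylbutanoic acid | CC(C)[C@H](Cl)C(=O)O | intermediate
11 | (2S)-2-chloro-3-methylbutan-1-ol | CC(C)[C@H](Cl)CO | intermediate
12 | (2R)-2-(propan-2-yl)oxirane | CC(C)[C@@H]1CO1 | intermediate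
13 | dimethyl malonate | COC(=O)CC(=O)OC | starting material
14 | methyl (5S)-2-oxo-5-(propan-2-yl)oxolane-3-carboxylate (both C3 epimers) | CC(C)[C@@H]1CC(C(=O)OC)C(=O)O1 | intermediate (not isolated)
15 | (5S)-2-oxo-5-(propan-2-yl)oxolane-3-carboxylic acid (both C3 epimers) | CC(C)[C@@H]1CC(C(=O)O)C(=O)O1 | intermediate
16 | 1-(1H-imidazol-1-yl)-2-{5-[4-(methoxymethoxy)phenyl]-4-oxo-4H-pyran-2-yl}-5-methylhex-4-en-1-one | CC(C)=CCC(C(=O)n1ccnc1)C1=CC(=O)C(=CO1)c1ccc(OCOC)cc1 | intermediate (not isolated)
17 | (5S)-3-(2-{5-[4-(methoxymethoxy)phenyl]-4-oxo-4H-pyran-2-yl}-5-methylhex-4-enoyl)-5-(propan-2-yl)oxolan-2-one (epimers at the two enolisable carbons) | COCOc1ccc(cc1)C1=COC(=CC1=O)C(CC=C(C)C)C(=O)C1C[C@H](OC1=O)C(C)C | intermediate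
18 | 5,7-dihydroxy-6-[(2S)-2-hydroxy-3-methylbutyl]-3-[4-(methoxymethoxy)phenyl]-8-(3-methylbut-2-en-1-yl)-4H-chromen-4-one | COCOc1ccc(cc1)-c1coc2c(CC=C(C)C)c(O)c(C[C@H](O)C(C)C)c(O)c2c1=O | intermediate
19 | 5-hydroxy-6-[(2S)-2-hydroxy-3-methylbutyl]-7-(methoxymethoxy)-3-[4-(methoxymethoxy)phenyl]-8-(3-methylbut-2-en-1-yl)-4H-chromen-4-one | COCOc1ccc(cc1)-c1coc2c(CC=C(C)C)c(OCOC)c(C[C@H](O)C(C)C)c(O)c2c1=O | intermediate
20 | 6-[(2S)-2-hydroxy-3-methylbutyl]-5-methoxy-7-(methoxymethoxy)-3-[4-(methoxymethoxy)phenyl]-8-(3-methylbut-2-en-1-yl)-4H-chromen-4-one | COCOc1ccc(cc1)-c1coc2c(CC=C(C)C)c(OCOC)c(C[C@H](O)C(C)C)c(OC)c2c1=O | intermediate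
21 | 7-hydroxy-6-[(2S)-2-hydroxy-3-methylbutyl]-3-(4-hydroxyphenyl)-5-methoxy-8-(3-methylbut-2-en-1-yl)-4H-chromen-4-one | COc1c(C[C@H](O)C(C)C)c(O)c(CC=C(C)C)c2occ(-c3ccc(O)cc3)c(=O)c12 | target

## Step count and least certain steps

Total: 14 steps. Longest linear sequence: 10 steps (steps 1–5 and 10–14, from 1); the branch from 9 (steps 6–9) joins at step 10.

**Step 11 (key step, proposed new method).** The most likely failure is that the dianion does not close: deprotonation at C6 makes the lactone carbonyl part of an enolate and lowers its electrophilicity, so the substrate may persist until slower processes take over. Those are conjugate addition at C2 with opening of the pyranone, or retro-Claisen cleavage at C7 once alkoxide accumulates. A change of counter-ion or a protic Mg(OMe)2 medium would be tried first, but the fallback changes the approach.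

Fallback (known chemistry; sets out from 12 and 6, returns at 18): the pyranone is given up as nucleophile, ring A is made from an open chain by the classical base-mediated Claisen cyclisation of a 3,5,7-tricarbonyl ester, and ring C is closed last. 12 is opened by methyl acetoacetate (NaOMe, MeOH, reflux) to (5S)-3-acetyl-5-(propan-2-yl)oxolan-2-one F1. Its dianion (LiN(iPr)2, 2.1 equiv, THF, 0 °C) is alkylated at the terminal carbon by 6 to (5S)-3-(5-methylhex-4-enoyl)-5-(propan-2-yl)oxolan-2-one F2. The dianion of F2 is acylated at C8 by N-methoxy-N-methylacetamide to (5S)-3-[2-(3-methylbut-2-en-1-yl)-3-oxobutanoyl]-5-(propan-2-yl)oxolan-2-one F3. The trianion of F3 (LiN(iPr)2, 3.3 equiv) is acylated at its terminal methyl carbon by methyl [4-(methoxymethoxy)phenyl]acetate F4 (from methyl 4-hydroxyphenylacetate as in step 1; used in deficiency because it is enolisable) to (5S)-3-{6-[4-(methoxymethoxy)phenyl]-2-(3-methylbut-2-en-1-yl)-3,5-dioxohexanoyl}-5-(propan-2-yl)oxolan-2-one F5. Mg(OMe)2 in MeOH at reflux should then close ring A, with C4a now an ordinary beta-diketone carbon attacking the lactone carbonyl, to 2-[4-(methoxymethoxy)phenyl]-1-{2,4,6-trihydroxy-3-[(2S)-2-hydroxy-3-methylbutyl]-5-(3-methylbut-2-en-1-yl)phenyl}ethan-1-one F6. N,N-dimethylformamide dimethyl acetal (THF, 40 °C, then AcOH) adds C2 and closes ring C to 18. The cost is that ring C can close on either ortho hydroxyl, so 18 would be accompanied by 5,7-dihydroxy-8-[(2S)-2-hydroxy-3-methylbutyl]-3-[4-(methoxymethoxy)phenyl]-6-(3-methylbut-2-en-1-yl)-4H-chromen-4-one F7 and would have to be separated from it. The regiocontrol that the pyranone provides is lost, which is why this route is only the reserve.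

**Step 10.** The most likely failure is proton transfer from the acyl imidazolide 16, whose C8–H is activated twice, to the magnesium enolate, followed by ketene formation and self-condensation of the acyl donor in competition with C-acylation.

Fallback (sets out from 15 and 8, returns at 17): the basic enolate is replaced by a neutral C-acylation of a ketene silyl acetal. 15 is decarboxylated in toluene at 110 °C to (5S)-5-(propan-2-yl)oxolan-2-one F8, which is converted (LiN(iPr)2, THF, −78 °C; Me3SiCl) into trimethyl{[(5S)-5-(propan-2-yl)-4,5-dihydrofuran-2-yl]oxy}silane F9. 8 is turned into 2-{5-[4-(methoxymethoxy)phenyl]-4-oxo-4H-pyran-2-yl}-5-methylhex-4-enoyl chloride F10 with 1-chloro-N,N,2-trimethylprop-1-en-1-amine (CH2Cl2, 0 °C), a reagent that sets free neither acid nor base. F9 and F10 are combined in CH2Cl2 (ZnCl2 cat., 0 → 25 °C) and should give 17 with loss of Me3SiCl; no species is present that could deprotonate the acyl donor.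

**Step 4.** The most likely failure is over-alkylation through proton exchange between product and unreacted dienolate, with some attack through the tertiary terminus of the allylic bromide.

Fallback (sets out from 3, returns at 7): C8 is brought in with its prenyl group already attached. 5-Methylhex-4-enoic acid is converted into 5-methylhex-4-enoyl chloride F11 ((COCl)2, DMF cat., CH2Cl2) and used in place of acetyl chloride in the protocol of step 3. The open-chain diketone 1-(dimethylamino)-2-[4-(methoxymethoxy)phenyl]-9-methyldeca-1,8-diene-3,5-dione F12 is cyclised with AcOH as before and gives 7 directly, so that 5 and the lateral alkylation are bypassed. It is held in reserve only because the acid is a less common starting material than 6.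

**Step 14.** The most likely failure is acid-induced cyclisation of the prenyl group onto the liberated 7-hydroxyl (dimethylchroman formation), or hydration of the alkene, while the second acetal is still being cleaved.

Fallback (sets out from 18, returns at 21): orthogonal protection, so that the acid step is run while O7 is still blocked. 18 is allylated on O7 (allyl bromide, K2CO3, acetone) to 5-hydroxy-6-[(2S)-2-hydroxy-3-methylbutyl]-3-[4-(methoxymethoxy)phenyl]-8-(3-methylbut-2-en-1-yl)-7-(prop-2-en-1-yloxy)-4H-chromen-4-one F13. This is methylated as in step 13 to 6-[(2S)-2-hydroxy-3-methylbutyl]-5-methoxy-3-[4-(methoxymethoxy)phenyl]-8-(3-methylbut-2-en-1-yl)-7-(prop-2-en-1-yloxy)-4H-chromen-4-one F14. The single acetal on O4' is removed with HCl in MeOH to 6-[(2S)-2-hydroxy-3-methylbutyl]-3-(4-hydroxyphenyl)-5-methoxy-8-(3-methylbut-2-en-1-yl)-7-(prop-2-en-1-yloxy)-4H-chromen-4-one F15, in which no free hydroxyl flanks the prenyl group. The allyl ether is then cleaved with Pd(PPh3)4 (zerovalent palladium) and morpholine in THF to give 21.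

## Further compounds

F1 | step 11 | (5S)-3-acetyl-5-(propan-2-yl)oxolan-2-one | CC(=O)C1C[C@H](OC1=O)C(C)C
F2 | step 11 | (5S)-3-(5-methylhex-4-enoyl)-5-(propan-2-yl)oxolan-2-one | CC(C)=CCCC(=O)C1C[C@H](OC1=O)C(C)C
F3 | step 11 | (5S)-3-[2-(3-methylbut-2-en-1-yl)-3-oxobutanoyl]-5-(propan-2-yl)oxolan-2-one | CC(=O)C(CC=C(C)C)C(=O)C1C[C@H](OC1=O)C(C)C
F4 | step 11 | methyl [4-(methoxymethoxy)phenyl]acetate | COC(=O)Cc1ccc(OCOC)cc1
F5 | step 11 | (5S)-3-{6-[4-(methoxymethoxy)phenyl]-2-(3-methylbut-2-en-1-yl)-3,5-dioxohexanoyl}-5-(propan-2-yl)oxolan-2-one | COCOc1ccc(CC(=O)CC(=O)C(CC=C(C)C)C(=O)C2C[C@H](OC2=O)C(C)C)cc1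
F6 | step 11 | 2-[4-(methoxymethoxy)phenyl]-1-{2,4,6-trihydroxy-3-[(2S)-2-hydroxy-3-methylbutyl]-5-(3-methylbut-2-en-1-yl)phenyl}ethan-1-one | COCOc1ccc(CC(=O)c2c(O)c(CC=C(C)C)c(O)c(C[C@H](O)C(C)C)c2O)cc1
F7 | step 11 | 5,7-dihydroxy-8-[(2S)-2-hydroxy-3-methylbutyl]-3-[4-(methoxymethoxy)phenyl]-6-(3-methylbut-2-en-1-yl)-4H-chromen-4-one | COCOc1ccc(cc1)-c1coc2c(C[C@H](O)C(C)C)c(O)c(CC=C(C)C)c(O)c2c1=O
F8 | step 10 | (5S)-5-(propan-2-yl)oxolan-2-one | CC(C)[C@@H]1CCC(=O)O1
F9 | step 10 | trimethyl{[(5S)-5-(propan-2-yl)-4,5-dihydrofuran-2-yl]oxy}silane | CC(C)[C@@H]1CC=C(O[Si](C)(C)C)O1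
F10 | step 10 | 2-{5-[4-(methoxymethoxy)phenyl]-4-oxo-4H-pyran-2-yl}-5-methylhex-4-enoyl chloride | CC(C)=CCC(C(=O)Cl)C1=CC(=O)C(=CO1)c1ccc(OCOC)cc1
F11 | step 4 | 5-methylhex-4-enoyl chloride | CC(C)=CCCC(=O)Cl
F12 | step 4 | 1-(dimethylamino)-2-[4-(methoxymethoxy)phenyl]-9-methyldeca-1,8-diene-3,5-dione | CN(C)C=C(c1ccc(OCOC)cc1)C(=O)CC(=O)CCC=C(C)C
F13 | step 14 | 5-hydroxy-6-[(2S)-2-hydroxy-3-methylbutyl]-3-[4-(methoxymethoxy)phenyl]-8-(3-methylbut-2-en-1-yl)-7-(prop-2-en-1-yloxy)-4H-chromen-4-one | COCOc1ccc(cc1)-c1coc2c(CC=C(C)C)c(OCC=C)c(C[C@H](O)C(C)C)c(O)c2c1=O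
F14 | step 14 | 6-[(2S)-2-hydroxy-3-methylbutyl]-5-methoxy-3-[4-(methoxymethoxy)phenyl]-8-(3-methylbut-2-en-1-yl)-7-(prop-2-en-1-yloxy)-4H-chromen-4-one | COCOc1ccc(cc1)-c1coc2c(CC=C(C)C)c(OCC=C)c(C[C@H](O)C(C)C)c(OC)c2c1=O
F15 | step 14 | 6-[(2S)-2-hydroxy-3-methylbutyl]-3-(4-hydroxyphenyl)-5-methoxy-8-(3-methylbut-2-en-1-yl)-7-(prop-2-en-1-yloxy)-4H-chromen-4-one | Oc1ccc(cc1)-c1coc2c(CC=C(C)C)c(OCC=C)c(C[C@H](O)C(C)C)c(OC)c2c1=O
A1 | alternative 1 | tert-butyl{[(2S)-1-[3-iodo-2-methoxy-4,6-bis(methoxymethoxy)-5-(3-methylbut-2-en-1-yl)phenyl]-3-methylbutan-2-yl]oxy}dimethylsilane | COc1c(I)c(OCOC)c(CC=C(C)C)c(OCOC)c1C[C@H](O[Si](C)(C)C(C)(C)C)C(C)C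
A2 | alternative 1 | 2-{(Z)-2-ethoxy-1-[4-(methoxymethoxy)phenyl]ethenyl}-4,4,5,5-tetramethyl-1,3,2-dioxaborolane | CCO/C=C(\c1ccc(OCOC)cc1)B1OC(C)(C)C(C)(C)O1
A3 | alternative 1 | (2E)-1-{3-[(2S)-2-(tert-butyldimethylsilyloxy)-3-methylbutyl]-2-methoxy-4,6-bis(methoxymethoxy)-5-(3-methylbut-2-en-1-yl)phenyl}-3-ethoxy-2-[4-(methoxymethoxy)phenyl]prop-2-en-1-one | CCO/C=C(\c1ccc(OCOC)cc1)C(=O)c1c(OC)c(C[C@H](O[Si](C)(C)C(C)(C)C)C(C)C)c(OCOC)c(CC=C(C)C)c1OCOC
A4 | alternative 2 | 4-[(2S)-2-(tert-butyldimethylsilyloxy)-3-methylbutyl]-3-methoxycyclobut-2-en-1-one | COC1=CC(=O)C1C[C@H](O[Si](C)(C)C(C)(C)C)C(C)C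
A5 | alternative 2 | triisopropyl[(5-methylhex-4-en-1-yn-1-yl)oxy]silane | CC(C)=CCC#CO[Si](C(C)C)(C(C)C)C(C)C
A6 | alternative 2 | 2-[(2S)-2-(tert-butyldimethylsilyloxy)-3-methylbutyl]-3-methoxy-6-(3-methylbut-2-en-1-yl)-5-(triisopropylsilyloxy)phenol | COc1cc(O[Si](C(C)C)(C(C)C)C(C)C)c(CC=C(C)C)c(O)c1C[C@H](O[Si](C)(C)C(C)(C)C)C(C)C
A7 | alternative 3 | 4-[(2S)-2-(tert-butyldimethylsilyloxy)-3-methylbutyl]-3-methoxy-5-(methoxymethoxy)-6-(3-methylbut-2-en-1-yl)-2-(trimethylsilyl)phenyl trifluoromethanesulfonate | COc1c([Si](C)(C)C)c(OS(=O)(=O)C(F)(F)F)c(CC=C(C)C)c(OCOC)c1C[C@H](O[Si](C)(C)C(C)(C)C)C(C)C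
A8 | alternative 3 | cesium 3-methoxy-2-[4-(methoxymethoxy)phenyl]prop-2-enoate | [Cs+].[O-]C(=O)C(=COC)c1ccc(OCOC)cc1
A9 | alternative 3 | 6-[(2S)-2-(tert-butyldimethylsilyloxy)-3-methylbutyl]-5-methoxy-7-(methoxymethoxy)-3-[4-(methoxymethoxy)phenyl]-8-(3-methylbut-2-en-1-yl)-4H-chromen-4-one | COc1c(C[C@H](O[Si](C)(C)C(C)(C)C)C(C)C)c(OCOC)c(CC=C(C)C)c2occ(-c3ccc(OCOC)cc3)c(=O)c12
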